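**Retrosynthetic overview**

1. Target 21 ⇐ resorcinol 18 by methylation of the ring A C5 hydroxyl, BCl3 cleavage of the ring B methyl ether and tert-butyl ester, and hydrolysis of the ring A ethyl ester.
2. Feature: ring A has oxygen on C3 and C5 flanking chlorinated C4 (a 1,3-dicarbonyl pattern), CO2H on C1 and the aryl ether on C2. Ring A is therefore opened at C1–C2 to the aryloxy 5-chloro-2,4,6-trioxoheptanoate 16, whose chain C2, C7, C6, C5, C4, C3 become ring A C1, C2, C3, C4, C5, C6.
3. 16 ⇐ 15 ⇐ 14 ⇐ 13: the C2 ketone is carried as a silyl-protected carbinol (not as a ketal next to the ester) and is released last by neutral oxidation. Chlorine goes onto C5 while the C4/C6 diketone is the only 1,3-dicarbonyl.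
4. 13 ⇐ 6 + 10: the C5–C6 bond comes from C-acylation of the kinetic methyl enolate of 10 (from acetone 7 and ethyl glyoxylate 8). Acid 6 comes from 2,6-dihydroxy-4-methylbenzoic acid 1 and ethyl bromoacetate 4.
5. Ring order: ring B is bought intact and ring A is the only ring formed (step 11). The ring B carboxyl is carried as a tert-butyl ester so that the aryloxymethylene carbanion cannot close onto it.

Key step: step 11

Remark on the chemistry: the open-chain compounds 9, 10 and 13 to 16 are carried as racemates or diastereomer mixtures (C2, C5), since both centres become sp2 carbons of ring A; the target is achiral.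

**Route**

Step 1
Reactants: 1 2,6-dihydroxy-4-methylbenzoic acid
Product: 2 tert-butyl 2,6-dihydroxy-4-methylbenzoate
Conditions: Me2NCH(Ot-Bu)2 (4 equiv), PhMe, 80 °C
Reagents that add atoms: N,N-dimethylformamide di-tert-butyl acetal, CN(C)C(OC(C)(C)C)OC(C)(C)C
Why: Acetal-mediated alkylative esterification transfers tert-butyl to the carboxylate through an alkoxyiminium ion pair and should leave both phenolic hydroxyls free.

Step 2
Reactants: 2 tert-butyl 2,6-dihydroxy-4-methylbenzoate
Product: 3 tert-butyl 2-hydroxy-6-methoxy-4-methylbenzoate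
Conditions: MeI (1.05 equiv), K2CO3 (1.1 equiv), acetone, rt
Reagents that add atoms: iodomethane, CI
Why: Williamson etherification should stop at the monoether because the remaining hydroxyl is then locked in a hydrogen bond to the ester carbonyl and is much less reactive.

Step 3
Reactants: 3 tert-butyl 2-hydroxy-6-methoxy-4-methylbenzoate; 4 ethyl bromoacetate
Product: 5 tert-butyl 2-(2-ethoxy-2-oxoethoxy)-6-methoxy-4-methylbenzoate
Conditions: K2CO3 (2 equiv), DMF, 60 °C
Reagents that add atoms: none
Why: Williamson O-alkylation with the activated α-bromo ester in warm DMF overcomes the chelation of the phenol, and the tert-butyl ester cannot take part in a Dieckmann closure.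

Step 4
Reactants: 5 tert-butyl 2-(2-ethoxy-2-oxoethoxy)-6-methoxy-4-methylbenzoate
Product: 6 2-[2-(tert-butoxycarbonyl)-3-methoxy-5-methylphenoxy]acetic acid
Conditions: LiOH·H2O (1.5 equiv), THF/H2O, 0 °C → rt; then 1 M HCl to pH 3 at 0 °C
Reagents that add atoms: lithium hydroxide, [Li+].[OH-]
Why: Saponification should be selective for the unhindered aliphatic ethyl ester, because the di-ortho-substituted tert-butyl benzoate is inert to hydroxide.

Step 5
Reactants: 7 acetone; 8 ethyl glyoxylate
Product: 9 ethyl 2-hydroxy-4-oxopentanoate (racemic)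
Conditions: DL-proline (20 mol %), acetone (solvent), rt
Reagents that add atoms: none
Why: Enamine-catalysed direct aldol addition of acetone to the aldehyde of freshly distilled ethyl glyoxylate; the racemic catalyst gives the racemic carbinol, and its configuration does not matter because C2 is oxidized later.

Step 6
Reactants: 9 ethyl 2-hydroxy-4-oxopentanoate
Product: 10 ethyl 2-[(tert-butyldimethylsilyl)oxy]-4-oxopentanoate (racemic)
Conditions: TBSCl (1.2 equiv), imidazole (2.5 equiv), DMF, 0 °C → rt
Reagents that add atoms: tert-butyldimethylsilyl chloride, CC(C)(C)[Si](C)(C)Cl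
Why: Standard silylation of a secondary alcohol; it holds C2 at the carbinol level so that C3 is not activated in the later chlorination.

Step 7
Reactants: 6 2-[2-(tert-butoxycarbonyl)-3-methoxy-5-methylphenoxy]acetic acid; 10 ethyl 2-[(tert-butyldimethylsilyl)oxy]-4-oxopentanoate
Product: 13 ethyl 7-[2-(tert-butoxycarbonyl)-3-methoxy-5-methylphenoxy]-2-[(tert-butyldimethylsilyl)oxy]-4,6-dioxoheptanoate, via acyl imidazolide 11 (not isolated), via lithium enolate 12 (not isolated)
Conditions: 6, CDI (1.1 equiv), THF, rt, then argon purge to expel CO2; added to 10 (3.3 equiv), LiN(i-Pr)2 (3.3 equiv), THF, −78 °C; −78 → −40 °C; AcOH quench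
Reagents that add atoms: none
Why: Claisen-type C-acylation of the kinetic methyl-side lithium enolate by the acyl imidazolide forms the C5–C6 bond; three equivalents of enolate are used because the liberated imidazole and the acidic diketone product each consume one, and the surplus ketone is recoverable.

Step 8
Reactants: 13 ethyl 7-[2-(tert-butoxycarbonyl)-3-methoxy-5-methylphenoxy]-2-[(tert-butyldimethylsilyl)oxy]-4,6-dioxoheptanoate
Product: 14 ethyl 7-[2-(tert-butoxycarbonyl)-3-methoxy-5-methylphenoxy]-2-[(tert-butyldimethylsilyl)oxy]-5-chloro-4,6-dioxoheptanoate (diastereomer mixture, enolized)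
Conditions: NCS (1.0 equiv), CH2Cl2, 0 °C → rt
Reagents that add atoms: N-chlorosuccinimide, O=C1CCC(=O)N1Cl
Why: Electrophilic α-chlorination of the enol of the only 1,3-diketone puts chlorine on its central carbon C5; the new C5 centre is uncontrolled and epimerizable and is erased on aromatization.

Step 9
Reactants: 14 ethyl 7-[2-(tert-butoxycarbonyl)-3-methoxy-5-methylphenoxy]-2-[(tert-butyldimethylsilyl)oxy]-5-chloro-4,6-dioxoheptanoate
Product: 15 ethyl 7-[2-(tert-butoxycarbonyl)-3-methoxy-5-methylphenoxy]-5-chloro-2-hydroxy-4,6-dioxoheptanoate (diastereomer mixture, in equilibrium with its cyclic hemiketal)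
Conditions: HF·pyridine, pyridine, THF, 0 °C → rt
Reagents that add atoms: none
Why: Fluoride-mediated desilylation; the pyridine buffer keeps the medium too weakly acidic to dehydrate the δ-hydroxy β-diketone or cleave the tert-butyl ester.

Step 10
Reactants: 15 ethyl 7-[2-(tert-butoxycarbonyl)-3-methoxy-5-methylphenoxy]-5-chloro-2-hydroxy-4,6-dioxoheptanoate
Product: 16 ethyl 7-[2-(tert-butoxycarbonyl)-3-methoxy-5-methylphenoxy]-5-chloro-2,4,6-trioxoheptanoate (racemic, enolized)
Conditions: Dess–Martin periodinane (1.3 equiv), CH2Cl2, 0 °C → rt; aq. Na2S2O3, pH 7 buffer; used crude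
Reagents that add atoms: none
Why: Dess–Martin oxidation of the α-hydroxy ester (a β-hydroxy ketone) to the 1,3-dicarbonyl releases the α-keto ester under neutral conditions, avoiding the acid that would drive pyranone formation.

Step 11
Reactants: 16 ethyl 7-[2-(tert-butoxycarbonyl)-3-methoxy-5-methylphenoxy]-5-chloro-2,4,6-trioxoheptanoate
Product: 18 ethyl 2-[2-(tert-butoxycarbonyl)-3-methoxy-5-methylphenoxy]-4-chloro-3,5-dihydroxybenzoate, via aldol adduct 17 (not isolated)
Conditions: DBU (1.2 equiv), THF, 0 °C → rt; AcOH quench, cold dilute HCl wash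
Reagents that add atoms: none
Why: One equivalent of base gives a monoanion that equilibrates through its tautomers, and in the C6=C7 enolate tautomer (the aryloxymethylene carbon, acidified by the ether oxygen) C2 is still a free ketone, so C7 adds to C2 to give adduct 17, which loses water by E1cB (C3–H, C2–OH) and tautomerizes irreversibly to resorcinol 18; excess base is avoided because a C2/C4 enolate would deactivate C2. The closest known reaction type is the base-mediated intramolecular aldol condensation and aromatization of 2,4,6-triketones and triketo esters to resorcinols (biomimetic polyketide folding). Ring A closes by a 6-(enolendo)-exo-trig aldol that forms the chain C7–C2 bond (ring A C2–C1); the enolate carbon C6 lies inside the new ring, so the closure is enolendo and not enolexo. No stereocentre is set, since the centres of 16 and 17 all become aromatic carbons. The step needs C-attack of C7 on C2 in preference to O-cyclization to a 4-pyranone, attack of C5 on the C1 ester and attack of C7 on the ring B ester. This is secured by the α-keto ester carbonyl being far more electrophilic than either ester, by the aprotic non-dehydrating base (hemiketal formation through oxygen stays reversible and only the C-aldol can aromatize), by the chlorine that keeps C5 a hindered, enolized and weakly nucleophilic carbon, and by the di-ortho-substituted tert-butyl ester on ring B, which blocks the Dieckmann closure to a benzofuranone.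

Step 12
Reactants: 18 ethyl 2-[2-(tert-butoxycarbonyl)-3-methoxy-5-methylphenoxy]-4-chloro-3,5-dihydroxybenzoate
Product: 19 ethyl 2-[2-(tert-butoxycarbonyl)-3-methoxy-5-methylphenoxy]-4-chloro-3-hydroxy-5-methoxybenzoate
Conditions: MeI (1.05 equiv), K2CO3 (1.1 equiv), acetone, 0 °C → rt
Reagents that add atoms: iodomethane, CI
Why: Williamson O-methylation should favour the C5 hydroxyl, which has only chlorine as an ortho neighbour, over the C3 hydroxyl, which sits between chlorine and the bulky aryloxy group carrying the tert-butyl ester; one equivalent of base and reagent limits bis-methylation.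

Step 13
Reactants: 19 ethyl 2-[2-(tert-butoxycarbonyl)-3-methoxy-5-methylphenoxy]-4-chloro-3-hydroxy-5-methoxybenzoate
Product: 20 2-[3-chloro-6-(ethoxycarbonyl)-2-hydroxy-4-methoxyphenoxy]-6-hydroxy-4-methylbenzoic acid
Conditions: BCl3 (1 M in CH2Cl2, 4 equiv), CH2Cl2, −78 → 0 °C; H2O
Reagents that add atoms: none
Why: Chelation-controlled Lewis acid dealkylation cleaves only the methyl ether ortho to the ring B carbonyl and also ionizes the tert-butyl ester, while the unchelated ring A methyl ether next to chlorine and the ethyl ester should survive at or below 0 °C.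

Step 14
Reactants: 20 2-[3-chloro-6-(ethoxycarbonyl)-2-hydroxy-4-methoxyphenoxy]-6-hydroxy-4-methylbenzoic acid
Product: 21 2-(6-carboxy-3-chloro-2-hydroxy-4-methoxyphenoxy)-6-hydroxy-4-methylbenzoic acid (target)
Conditions: LiOH·H2O (6 equiv), THF/H2O, rt → 40 °C; then 1 M HCl to pH 2 at 0 °C
Reagents that add atoms: lithium hydroxide, [Li+].[OH-]
Why: Saponification of the remaining ethyl ester, which has a single ortho substituent, gives the diacid, and any seven-membered lactone formed between the ring B carboxyl and the ring A C3 hydroxyl in step 13 would be opened by hydroxide to the same product.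

**Compound list**

1 | 2,6-dihydroxy-4-methylbenzoic acid | Cc1cc(O)c(C(=O)O)c(O)c1 | starting material
2 | tert-butyl 2,6-dihydroxy-4-methylbenzoate | Cc1cc(O)c(C(=O)OC(C)(C)C)c(O)c1 | intermediate
3 | tert-butyl 2-hydroxy-6-methoxy-4-methylbenzoate | COc1cc(C)cc(O)c1C(=O)OC(C)(C)C | intermediate
4 | ethyl bromoacetate | CCOC(=O)CBr | starting material
5 | tert-butyl 2-(2-ethoxy-2-oxoethoxy)-6-methoxy-4-methylbenzoate | CCOC(=O)COc1cc(C)cc(OC)c1C(=O)OC(C)(C)C | intermediate
6 | 2-[2-(tert-butoxycarbonyl)-3-methoxy-5-methylphenoxy]acetic acid | OC(=O)COc1cc(C)cc(OC)c1C(=O)OC(C)(C)C | intermediate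
7 | acetone | CC(C)=O | starting material
8 | ethyl glyoxylate | CCOC(=O)C=O | starting material
9 | ethyl 2-hydroxy-4-oxopentanoate (racemic) | CCOC(=O)C(O)CC(C)=O | intermediate
10 | ethyl 2-[(tert-butyldimethylsilyl)oxy]-4-oxopentanoate (racemic) | CCOC(=O)C(CC(C)=O)O[Si](C)(C)C(C)(C)C | intermediate
11 | tert-butyl 2-[2-(1H-imidazol-1-yl)-2-oxoethoxy]-6-methoxy-4-methylbenzoate (acyl imidazolide of 6) | O=C(COc1cc(C)cc(OC)c1C(=O)OC(C)(C)C)n1ccnc1 | intermediate
12 | lithium enolate of 10 at the methyl terminus (racemic) | [Li+].C=C([O-])CC(O[Si](C)(C)C(C)(C)C)C(=O)OCC | intermediate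
13 | ethyl 7-[2-(tert-butoxycarbonyl)-3-methoxy-5-methylphenoxy]-2-[(tert-butyldimethylsilyl)oxy]-4,6-dioxoheptanoate (racemic, enolized) | CCOC(=O)C(CC(=O)CC(=O)COc1cc(C)cc(OC)c1C(=O)OC(C)(C)C)O[Si](C)(C)C(C)(C)C | intermediate
14 | ethyl 7-[2-(tert-butoxycarbonyl)-3-methoxy-5-methylphenoxy]-2-[(tert-butyldimethylsilyl)oxy]-5-chloro-4,6-dioxoheptanoate (diastereomer mixture) | CCOC(=O)C(CC(=O)C(Cl)C(=O)COc1cc(C)cc(OC)c1C(=O)OC(C)(C)C)O[Si](C)(C)C(C)(C)C | intermediate
15 | ethyl 7-[2-(tert-butoxycarbonyl)-3-methoxy-5-methylphenoxy]-5-chloro-2-hydroxy-4,6-dioxoheptanoate (diastereomer mixture) | CCOC(=O)C(O)CC(=O)C(Cl)C(=O)COc1cc(C)cc(OC)c1C(=O)OC(C)(C)C | intermediate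
16 | ethyl 7-[2-(tert-butoxycarbonyl)-3-methoxy-5-methylphenoxy]-5-chloro-2,4,6-trioxoheptanoate (racemic, enolized) | CCOC(=O)C(=O)CC(=O)C(Cl)C(=O)COc1cc(C)cc(OC)c1C(=O)OC(C)(C)C | intermediate
17 | ethyl 2-[2-(tert-butoxycarbonyl)-3-methoxy-5-methylphenoxy]-4-chloro-1-hydroxy-3,5-dioxocyclohexane-1-carboxylate (stereoisomer mixture) | CCOC(=O)C1(O)CC(=O)C(Cl)C(=O)C1Oc1cc(C)cc(OC)c1C(=O)OC(C)(C)C | intermediate
18 | ethyl 2-[2-(tert-butoxycarbonyl)-3-methoxy-5-methylphenoxy]-4-chloro-3,5-dihydroxybenzoate | CCOC(=O)c1cc(O)c(Cl)c(O)c1Oc1cc(C)cc(OC)c1C(=O)OC(C)(C)C | intermediate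
19 | ethyl 2-[2-(tert-butoxycarbonyl)-3-methoxy-5-methylphenoxy]-4-chloro-3-hydroxy-5-methoxybenzoate | CCOC(=O)c1cc(OC)c(Cl)c(O)c1Oc1cc(C)cc(OC)c1C(=O)OC(C)(C)C | intermediate
20 | 2-[3-chloro-6-(ethoxycarbonyl)-2-hydroxy-4-methoxyphenoxy]-6-hydroxy-4-methylbenzoic acid | CCOC(=O)c1cc(OC)c(Cl)c(O)c1Oc1cc(C)cc(O)c1C(=O)O | intermediate
21 | 2-(6-carboxy-3-chloro-2-hydroxy-4-methoxyphenoxy)-6-hydroxy-4-methylbenzoic acid | COc1cc(C(=O)O)c(Oc2cc(C)cc(O)c2C(=O)O)c(O)c1Cl | target

**Step count**

Total steps: 14. Longest linear sequence: 12 steps (steps 1 to 4 and 7 to 14 from 1); steps 5 and 6 form the side branch.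

**Steps most likely to fail**

Step 11 (ring A closure). The enolized triketone may close through oxygen and then lose water to a 4-pyranone, may undergo retro-Claisen cleavage at the chlorinated diketone, or may stall at adduct 17. The fallback sets out from 16 and comes back at 18. Compound 16 would be cyclodehydrated on purpose (TFAA, pyridine, CH2Cl2, 0 °C) to the stable pyranone ethyl 6-{[2-(tert-butoxycarbonyl)-3-methoxy-5-methylphenoxy]methyl}-5-chloro-4-oxo-4H-pyran-2-carboxylate F1, which can be purified. Aqueous KOH in THF (0 °C → rt) should open the pyranone by conjugate addition of hydroxide, and the triketo carboxylate should reclose through carbon in the strongly basic aqueous medium (the classical pyranone-to-resorcinol conversion). This would give 2-[2-(tert-butoxycarbonyl)-3-methoxy-5-methylphenoxy]-4-chloro-3,5-dihydroxybenzoic acid F2. Its carboxyl group alone would be ethylated with EtI and KHCO3 in DMF to return to 18.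

Step 12 (site-selective methylation). Discrimination between the two ring A hydroxyls may be incomplete, and bis-methylation may compete. The fallback sets out from 18 and comes back at 21; it masks the C3 hydroxyl by the only lactone the geometry allows.
- TFA in CH2Cl2 would remove the tert-butyl ester to give 2-[3-chloro-6-(ethoxycarbonyl)-2,4-dihydroxyphenoxy]-6-methoxy-4-methylbenzoic acid F3.
- Lactonization under high dilution (EDC·HCl, DMAP, CH2Cl2) can engage only the C3 hydroxyl and should give the depsidone ethyl 9-chloro-8-hydroxy-1-methoxy-3-methyl-11-oxo-11H-dibenzo[b,e][1,4]dioxepine-6-carboxylate F4.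
- Methylation of the single free hydroxyl (MeI, K2CO3, acetone) would give ethyl 9-chloro-1,8-dimethoxy-3-methyl-11-oxo-11H-dibenzo[b,e][1,4]dioxepine-6-carboxylate F5.
- BCl3 (CH2Cl2, −78 → 0 °C) would cleave the methyl ether ortho to the lactone carbonyl to give ethyl 9-chloro-1-hydroxy-8-methoxy-3-methyl-11-oxo-11H-dibenzo[b,e][1,4]dioxepine-6-carboxylate F6.
- LiOH in THF/H2O would open the lactone and hydrolyse the ethyl ester to give 21.

Step 7 (enolate C-acylation). Proton transfer between the enolate, the acyl donor and the product may erode the conversion, the enolate may equilibrate to the internal position and eliminate silanolate, and O-acylation may compete. The fallback sets out from 5 (with 10) and comes back at 13; it replaces the acylation by an aldol addition and oxidation. i-Bu2AlH (1.05 equiv, CH2Cl2, −78 °C) would reduce the aliphatic ester of 5 to the aldehyde tert-butyl 2-methoxy-4-methyl-6-(2-oxoethoxy)benzoate F7. Addition of the lithium enolate of 10 (LiN(i-Pr)2, THF, −78 °C, about one equivalent, since the aldolate is not acidic) would give ethyl 7-[2-(tert-butoxycarbonyl)-3-methoxy-5-methylphenoxy]-2-[(tert-butyldimethylsilyl)oxy]-6-hydroxy-4-oxoheptanoate F8. Dess–Martin oxidation of the β-hydroxy ketone would give 13.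

**Further compounds**

F1 | step 11 | ethyl 6-{[2-(tert-butoxycarbonyl)-3-methoxy-5-methylphenoxy]methyl}-5-chloro-4-oxo-4H-pyran-2-carboxylate | CCOC(=O)C1=CC(=O)C(Cl)=C(COc2cc(C)cc(OC)c2C(=O)OC(C)(C)C)O1
F2 | step 11 | 2-[2-(tert-butoxycarbonyl)-3-methoxy-5-methylphenoxy]-4-chloro-3,5-dihydroxybenzoic acid | OC(=O)c1cc(O)c(Cl)c(O)c1Oc1cc(C)cc(OC)c1C(=O)OC(C)(C)C
F3 | step 12 | 2-[3-chloro-6-(ethoxycarbonyl)-2,4-dihydroxyphenoxy]-6-methoxy-4-methylbenzoic acid | CCOC(=O)c1cc(O)c(Cl)c(O)c1Oc1cc(C)cc(OC)c1C(=O)O
F4 | step 12 | ethyl 9-chloro-8-hydroxy-1-methoxy-3-methyl-11-oxo-11H-dibenzo[b,e][1,4]dioxepine-6-carboxylate | CCOC(=O)c1cc(O)c(Cl)c2OC(=O)c3c(OC)cc(C)cc3Oc12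
F5 | step 12 | ethyl 9-chloro-1,8-dimethoxy-3-methyl-11-oxo-11H-dibenzo[b,e][1,4]dioxepine-6-carboxylate | CCOC(=O)c1cc(OC)c(Cl)c2OC(=O)c3c(OC)cc(C)cc3Oc12
F6 | step 12 | ethyl 9-chloro-1-hydroxy-8-methoxy-3-methyl-11-oxo-11H-dibenzo[b,e][1,4]dioxepine-6-carboxylate | CCOC(=O)c1cc(OC)c(Cl)c2OC(=O)c3c(O)cc(C)cc3Oc12
F7 | step 7 | tert-butyl 2-methoxy-4-methyl-6-(2-oxoethoxy)benzoate | O=CCOc1cc(C)cc(OC)c1C(=O)OC(C)(C)C
F8 | step 7 | ethyl 7-[2-(tert-butoxycarbonyl)-3-methoxy-5-methylphenoxy]-2-[(tert-butyldimethylsilyl)oxy]-6-hydroxy-4-oxoheptanoate | CCOC(=O)C(CC(=O)CC(O)COc1cc(C)cc(OC)c1C(=O)OC(C)(C)C)O[Si](C)(C)C(C)(C)C
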